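**Plan**
- Retrosynthesis: the phenol protecting groups come off first, then the two C–B bonds on C9 and C9' are exchanged for C–H, then C8–C9 and C8'–C9' are cut to leave a vicinal C8,C8'-bis(boronate), then both C–B bonds are removed to give an E C8=C8' alkene, which is finally split into two allylarenes.
- Forward: no ring is made, since rings A and B are bought. The chain is joined at C8=C8' by cross-metathesis, borylated on both carbons, extended by C9 and C9', reduced at boron and deprotected.
- Enabling feature: two allylbenzenes coupled through their terminal carbons already contain ring A, ring B, C7, C8, C8' and C7'; only the methyl carbons C9 and C9' are missing. These hang on the neighbouring methines C8 and C8', so an E-alkene can be turned into two like-configured C–B bonds that each take up one carbon.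
- Stereochemistry: C8 and C8' (both R) are set together by one ligand-controlled syn-diboration of the E-alkene and are kept by the retentive 1,2-shifts and all later steps.

Key step: step 4

Assumption: (S)-QUINAP is taken to be the ligand antipode that delivers both borons to the Re,Re face of the E-alkene (C8 and C8' both R); if the facial sense is the reverse, (R)-QUINAP is used in step 3 and nothing else changes.

**Step 1**
Reactants: 1 methoxyeugenol (4-allyl-2,6-dimethoxyphenol)
Product: 2 5-allyl-2-(benzyloxy)-1,3-dimethoxybenzene
Conditions: BnBr (1.2 equiv), K2CO3 (2 equiv), DMF, 60 °C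
Reagents that add atoms: benzyl bromide, BrCc1ccccc1
Why: Williamson ether synthesis, in which the phenoxide formed with K2CO3 is benzylated on oxygen, masking the acidic phenol from the boron and organolithium reagents of steps 3 to 5 while the allyl group is untouched.

**Step 2**
Reactants: 2 5-allyl-2-(benzyloxy)-1,3-dimethoxybenzene (3 equiv); 3 myristicin (6-allyl-4-methoxy-1,3-benzodioxole, 1 equiv)
Product: 4 6-[(2E)-4-(4-benzyloxy-3,5-dimethoxyphenyl)but-2-en-1-yl]-4-methoxy-1,3-benzodioxole
Conditions: second-generation Grubbs catalyst RuCl2(=CHPh)(H2IMes)(PCy3) (5 mol %), 1,4-benzoquinone (10 mol %), CH2Cl2, 40 °C, argon sweep; E-isomer separated on AgNO3-impregnated silica gel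
Reagents that add atoms: none
Why: Olefin cross-metathesis of two unhindered allylarenes is driven by loss of ethylene and equilibrates toward the E-alkene, the excess of 2 biases the statistics toward the heterodimer, benzoquinone suppresses double-bond migration into conjugation, and the minor Z-isomer is removed because syn-addition to it would give the unlike diastereomer.

**Step 3**
Reactants: 4 the E-1,4-diarylbut-2-ene; 5 bis(catecholato)diboron (1.3 equiv)
Product: 7 (2R,3R)-1-(4-benzyloxy-3,5-dimethoxyphenyl)-4-(7-methoxy-1,3-benzodioxol-5-yl)butane-2,3-diyl bis(pinacol boronate), via bis(catechol boronate) 6 (not isolated)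
Conditions: Rh(acac)(nbd) (5 mol %), (S)-QUINAP (5 mol %), THF, rt; then pinacol (5 equiv), rt
Reagents that add atoms: bis(catecholato)diboron (5), c1ccc2OB(B3Oc4ccccc4O3)Oc2c1; pinacol, CC(C)(O)C(C)(C)O
Why: Rhodium-catalysed enantioselective 1,2-diboration, in which the B–B bond adds to the monovalent rhodium–QUINAP complex and alkene insertion followed by C–B reductive elimination places both borons on one face, so the E-geometry fixes the like relationship and the ligand selects the Re,Re face to set C8 and C8' as (R,R); transesterification with pinacol then gives the stable ester.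

**Step 4**
Reactants: 7 the (2R,3R)-vicinal bis(pinacol boronate); 8 bromochloromethane (6 equiv)
Product: 10 (2R,3R)-2-(4-benzyloxy-3,5-dimethoxybenzyl)-3-[(7-methoxy-1,3-benzodioxol-5-yl)methyl]butane-1,4-diyl bis(pinacol boronate), via dilithium bis(chloromethyl)boronate complex 9 (not isolated)
Conditions: BrCH2Cl, n-BuLi (5 equiv, added slowly), THF, −78 °C; then warm to rt, 12 h
Reagents that add atoms: bromochloromethane (8), ClCBr
Why: Bromine–lithium exchange between n-BuLi and BrCH2Cl at −78 °C generates LiCH2Cl in the presence of 7, and the carbenoid adds to both tricoordinate borons to give the bis(ate) complex 9; on warming, each secondary alkyl group shifts from boron to the CH2 carbon anti to the departing chloride, a 1,2-metallate rearrangement that forms C8–C9 and C8'–C9'. The closest known reaction type is the Matteson homologation of secondary alkyl pinacol boronic esters with chloromethyllithium, and double homologation of vicinal bis(boronates) obtained by alkene diboration is the direct analogy. No ring is closed. No new stereocentre arises, because C8 and C8' are the migrating termini and the shift proceeds with retention, so the (R,R) pair set in step 3 passes unchanged into 10. The step needs exactly one insertion per boron, which should be secured because ate-complex formation at −78 °C is much faster than migration and the excess carbenoid decomposes on warming before any tricoordinate primary boronate is regenerated. Carbon rather than a pinacol oxygen migrates, as is usual for pinacolato ate complexes.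

**Step 5**
Reactants: 10 the (2R,3R)-butane-1,4-diyl bis(pinacol boronate)
Product: 12 6-[(2R,3R)-4-(4-benzyloxy-3,5-dimethoxyphenyl)-2,3-dimethylbutyl]-4-methoxy-1,3-benzodioxole, via dilithium bis(phenyl)boronate complex 11 (not isolated)
Conditions: PhLi (2.2 equiv), Et2O, 0 °C to rt; solvent removed; then Ir[dF(CF3)ppy]2(dtbbpy)PF6 (2 mol %), PhSH (3 equiv), MeOH/acetone (1:1), blue LEDs, rt
Reagents that add atoms: none
Why: Photoredox protodeboronation of primary alkyl pinacol boronic esters through their aryl ate complexes, in which the excited trivalent iridium photocatalyst oxidises each boronate complex to a primary alkyl radical and PhBpin, the radical takes a hydrogen atom from thiophenol, and the stereocentres next to the radical carbons are not involved.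

**Step 6**
Reactants: 12 the benzyl- and methylene-protected lignan
Product: 13 sauriol B, 5-[(2R,3R)-4-(4-hydroxy-3,5-dimethoxyphenyl)-2,3-dimethylbutyl]-3-methoxybenzene-1,2-diol
Conditions: BCl3 (8 equiv), pentamethylbenzene (3 equiv), CH2Cl2, −78 °C to rt; then H2O, 0 °C
Reagents that add atoms: none
Why: BCl3 cleaves the aryl benzyl ether at low temperature (the benzyl cation is trapped by pentamethylbenzene) and on warming opens the methylenedioxy acetal in preference to the aryl methyl ethers, a known chemoselectivity of this Lewis acid, and aqueous work-up hydrolyses the aryl borates and the chloromethyl ether to the three free phenols.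

**Compound list**
1 | methoxyeugenol (4-allyl-2,6-dimethoxyphenol) | COc1cc(CC=C)cc(OC)c1O | starting material
2 | 5-allyl-2-(benzyloxy)-1,3-dimethoxybenzene | COc1cc(CC=C)cc(OC)c1OCc1ccccc1 | intermediate
3 | myristicin (6-allyl-4-methoxy-1,3-benzodioxole) | COc1cc(CC=C)cc2OCOc12 | starting material
4 | 6-[(2E)-4-(4-benzyloxy-3,5-dimethoxyphenyl)but-2-en-1-yl]-4-methoxy-1,3-benzodioxole | COc1cc(C/C=C/Cc2cc(OC)c(OCc3ccccc3)c(OC)c2)cc2OCOc12 | intermediate
5 | bis(catecholato)diboron | c1ccc2OB(B3Oc4ccccc4O3)Oc2c1 | starting material
6 | (2R,3R)-1-(4-benzyloxy-3,5-dimethoxyphenyl)-4-(7-methoxy-1,3-benzodioxol-5-yl)butane-2,3-diyl bis(catechol boronate) | COc1cc(C[C@@H](B2Oc3ccccc3O2)[C@H](B2Oc3ccccc3O2)Cc2cc(OC)c(OCc3ccccc3)c(OC)c2)cc2OCOc12 | intermediate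
7 | (2R,3R)-1-(4-benzyloxy-3,5-dimethoxyphenyl)-4-(7-methoxy-1,3-benzodioxol-5-yl)butane-2,3-diyl bis(pinacol boronate) | COc1cc(C[C@@H](B2OC(C)(C)C(C)(C)O2)[C@H](B2OC(C)(C)C(C)(C)O2)Cc2cc(OC)c(OCc3ccccc3)c(OC)c2)cc2OCOc12 | intermediate
8 | bromochloromethane | ClCBr | starting material
9 | dilithium bis(ate) complex of 7, each boron carrying the secondary alkyl group, the pinacolato ligand and a chloromethyl group, (2R,3R) | [Li+].[Li+].COc1cc(C[C@@H]([B-]2(CCl)OC(C)(C)C(C)(C)O2)[C@H]([B-]2(CCl)OC(C)(C)C(C)(C)O2)Cc2cc(OC)c(OCc3ccccc3)c(OC)c2)cc2OCOc12 | intermediate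
10 | (2R,3R)-2-(4-benzyloxy-3,5-dimethoxybenzyl)-3-[(7-methoxy-1,3-benzodioxol-5-yl)methyl]butane-1,4-diyl bis(pinacol boronate) | COc1cc(C[C@@H](CB2OC(C)(C)C(C)(C)O2)[C@H](CB2OC(C)(C)C(C)(C)O2)Cc2cc(OC)c(OCc3ccccc3)c(OC)c2)cc2OCOc12 | intermediate
11 | dilithium bis(ate) complex of 10, each boron carrying the primary alkyl group, the pinacolato ligand and a phenyl group, (2R,3R) | [Li+].[Li+].COc1cc(C[C@@H](C[B-]2(c3ccccc3)OC(C)(C)C(C)(C)O2)[C@H](C[B-]2(c3ccccc3)OC(C)(C)C(C)(C)O2)Cc2cc(OC)c(OCc3ccccc3)c(OC)c2)cc2OCOc12 | intermediate
12 | 6-[(2R,3R)-4-(4-benzyloxy-3,5-dimethoxyphenyl)-2,3-dimethylbutyl]-4-methoxy-1,3-benzodioxole | COc1cc(C[C@@H](C)[C@H](C)Cc2cc(OC)c(OCc3ccccc3)c(OC)c2)cc2OCOc12 | intermediate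
13 | sauriol B, 5-[(2R,3R)-4-(4-hydroxy-3,5-dimethoxyphenyl)-2,3-dimethylbutyl]-3-methoxybenzene-1,2-diol | COc1cc(C[C@@H](C)[C@H](C)Cc2cc(OC)c(O)c(OC)c2)cc(O)c1O | target

**Step count**
Total: 6 steps. Longest linear sequence: 6 steps (1 to 13); compounds 3, 5 and 8 enter directly as purchased materials.

**Steps most likely to fail**

Step 4. The second boron sits next to an already tetracoordinate, crowded neighbour, so complexation there may stay incomplete and only one carbon may be inserted; alternatively a primary boronate released too early may take up a second carbon. The fallback sets out from 7 and separates C–C bond formation from the adjustment of oxidation level. Dichloromethyllithium (CH2Cl2, n-BuLi, THF, −100 °C) would be preformed in excess and 7 added, followed by ZnCl2 and warming to rt. This double insertion of a CHCl unit should give the (2R,3R)-1,4-dichlorobutane-1,4-diyl bis(pinacol boronate) F1, whose CHCl configuration is irrelevant. LiBHEt3 in THF (0 °C to rt) would then add hydride to each boron and expel chloride by a 1,2-hydride shift, returning to the route at 10.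

Step 5. Complexation of both borons by PhLi may be incomplete, or the primary radicals may add to the neighbouring electron-rich ring before hydrogen transfer. The fallback sets out from 10 and uses the classical deoxygenation. NaOH/H2O2 in THF/H2O (0 °C to rt) should give the (2R,3R)-2,3-bis(arylmethyl)butane-1,4-diol F2. MsCl and Et3N in CH2Cl2 at 0 °C should give the bis(methanesulfonate) F3. LiBHEt3 in THF at reflux should displace both sulfonates by hydride and return to the route at 12.

Step 6. A methyl ether flanked by two oxygens may be cleaved as well, or the benzyl cation may alkylate one of the electron-rich rings. The fallback sets out from 12 and removes the two groups separately by non-Lewis-acid methods. Pb(OAc)4 in benzene at 50 °C should acetoxylate the acetal carbon to give the 1,3-benzodioxol-2-yl acetate F4. Aqueous AcOH in THF at rt should hydrolyse it to the benzyl-protected catechol F5. Hydrogenolysis (H2, Pd/C, EtOAc, rt) should then return to the route at 13.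

**Further compounds**
F1 | step 4 | (2R,3R)-2-(4-benzyloxy-3,5-dimethoxybenzyl)-1,4-dichloro-3-[(7-methoxy-1,3-benzodioxol-5-yl)methyl]butane-1,4-diyl bis(pinacol boronate), mixture of epimers at the two CHCl carbons | COc1cc(C[C@@H](C(Cl)B2OC(C)(C)C(C)(C)O2)[C@H](C(Cl)B2OC(C)(C)C(C)(C)O2)Cc2cc(OC)c(OCc3ccccc3)c(OC)c2)cc2OCOc12
F2 | step 5 | (2R,3R)-2-(4-benzyloxy-3,5-dimethoxybenzyl)-3-[(7-methoxy-1,3-benzodioxol-5-yl)methyl]butane-1,4-diol | COc1cc(C[C@@H](CO)[C@H](CO)Cc2cc(OC)c(OCc3ccccc3)c(OC)c2)cc2OCOc12
F3 | step 5 | (2R,3R)-2-(4-benzyloxy-3,5-dimethoxybenzyl)-3-[(7-methoxy-1,3-benzodioxol-5-yl)methyl]butane-1,4-diyl bis(methanesulfonate) | COc1cc(C[C@@H](COS(C)(=O)=O)[C@H](COS(C)(=O)=O)Cc2cc(OC)c(OCc3ccccc3)c(OC)c2)cc2OCOc12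
F4 | step 6 | 6-[(2R,3R)-4-(4-benzyloxy-3,5-dimethoxyphenyl)-2,3-dimethylbutyl]-4-methoxy-1,3-benzodioxol-2-yl acetate, mixture of epimers at the acetal carbon | COc1cc(C[C@@H](C)[C@H](C)Cc2cc(OC)c(OCc3ccccc3)c(OC)c2)cc2OC(OC(C)=O)Oc12
F5 | step 6 | 5-[(2R,3R)-4-(4-benzyloxy-3,5-dimethoxyphenyl)-2,3-dimethylbutyl]-3-methoxybenzene-1,2-diol | COc1cc(C[C@@H](C)[C@H](C)Cc2cc(OC)c(OCc3ccccc3)c(OC)c2)cc(O)c1O
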